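The earlier runs and the new flask are simulated on assumed constants, noise included.

The ratio I wanted was target formed per partner charged, both in mM, and I built the whole problem around it.

| setting | delta | alpha | north-east | north |
|---|---|---|---|---|
| starting material | 20 mM (in portions, 3) | 20 mM (in portions, 3) | 20 mM (in portions, 3) | 20 mM |
| partner | 5.9 mM | 17 mM | 22.0 mM | 8.00 mM |
| remark | run made earlier; portions every 15 s | run made earlier; portions every 15 s | the portions of starting material follow each other after 15 s, the first at the start | everything together at the start |
| time |  |  | 4.0 min | 4.0 min |

| run | time / min | target / % |
|---|---|---|
| delta | 0.500 | 8 |
| delta | 1.00 | 14 |
| delta | 1.33 | 19 |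
| delta | 2.00 | 15 |
| delta | 2.50 | 14 |
| delta | 3.00 | 17 |
| alpha | 0.500 | 14 |
| alpha | 1.00 | 27 |
| alpha | 1.33 | 28 |
| alpha | 2.00 | 32 |
| alpha | 2.50 | 30 |
| alpha | 3.00 | 33 |

(readings scatter by 2 percentage points)

- the flask that ends with the higher amount of target, in percent of the starting material charged, or "neither" when 2 percentage points or less lies between them (north-east / north / neither)
- final target, as a percentage of the starting material charged, in north-east
- final target, as a percentage of the starting material charged, in north

I replaced each curve from 1.33 min on by its mean, 16.2% in delta and 30.8% in alpha, and such a mean carries an error of about 1 percentage point. That gave delta a capture share of 0.551, the target formed per partner charged, and alpha a lower one, 0.362.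

Then I built up north-east and north one process at a time. Take first the main chain: starting material gives open intermediate, partner gives second intermediate, and the two join to target. One partner then gives one target, so north-east reaches 100% and north 40.0%.

Next I added the decomposition of partner. Like the forward step it takes one partner at a turn, so I expected it to remove a share independent of the charge. To read that share I assumed the inverse capture share runs straight against c(partner), with slope 0.0855 /mM, a line through two points that tests nothing. At zero charge it gave 0.763, which lowers north-east to 83.9% and north to 30.5%.

Last came homo product, which takes two second intermediate at a turn, so I expected it to weigh more at higher charge. The line gave 0.313 at 22.0 mM, so 34.5% for north-east, and 20.1% for north, though that figure is read from runs with portions. The gap of 14 points exceeds the margin of 2 points, so I chose north-east.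

The forecast, reasoning that “the target is limited by partner”, gave 35% for north-east and 23% for north, both above my figures, and chose north-east.

North-east ended at 39.0% and north at 22.9%.

    partner → second intermediate (k = 0.0300 /s)
    open intermediate + second intermediate → target (k = 7.60 /M/s)
    starting material → open intermediate (k = 0.100 /s)
    2 second intermediate → homo product (k = 12.0 /M/s)
    partner → decomposed reagent (k = 0.0150 /s)

At 4.00 min north-east held 0% of its partner and still 61.0% as open intermediate, so partner acted as the limiting reagent although its charge of 22.0 mM stood against 20 mM of starting material. Its capture share came to 0.355, against my 0.313. The flask with the portions of north-east and the partner charge of north gave 19.3%, against 20.1% from the capture share line.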